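## The problem

Theaflavin (21) is a 3,4,6-trihydroxy-5H-benzo[7]annulen-5-one (a benzotropolone) that carries the same (2R,3R)-3,5,7-trihydroxychroman-2-yl unit twice, on the benzene ring at C1 and on the seven-membered ring at C8. Its four stereocentres form two remote pairs. Within a pair C2 and C3 can be related to each other, but neither pair can steer the other across the flat bicycle, so each pair needs reagent control, and in the less stable 2,3-cis sense. The benzene ring of the bicycle is pentasubstituted, with three contiguous carbon substituents (C1, C9a, C4a) beside two oxygens (C3, C4), so the order of substitution decides whether positions are unambiguous. The free tropolone is acidic and chelating, and once O-alkylated it is an electrophilic polyenone toward hydride and hard carbon nucleophiles. The liberated polyphenol is air-sensitive, its C2 centres epimerise in base and the benzylic C2–O1 bonds ionise in strong acid, so one set of hydrogenolysable groups and a mild last step are needed. The enabling feature is that the two oxygen-bearing tropolone carbons, C5 (on C4a) and C6, are neighbours, joined on the far side to C9a only by C7 and the C8=C9 double bond. A 2-formylaryl acrylate with a CH2CHO arm on its α-carbon therefore holds both carbons as aldehydes within reach, and the diol from their reductive coupling lies four hydrogens above the tropolone.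

## Retrosynthesis

**21 from 20.** Seven O–benzyl bonds are cut. Benzyl ethers are the one group that can mask the tropolone, the catechol and both phloroglucinol rings and still leave in a single neutral operation. The forward step must spare the tropolone ring and the two benzylic C2–O1 bonds.

**20 from 19, and 19 from 17 and 18.** In each chroman the C4–C4a bond and the O1–C2 bond are cut, which returns the bis(epoxy alcohol) 17 and two molecules of commercial 3,5-bis(benzyloxy)phenol 18. The neighbouring cut, C2 to the bicycle, would need a preformed enantiopure chroman and a C2 electrophile or nucleophile, and it tends to give the 2,3-trans series. The chosen cut takes ring A and O1 from a symmetrical phenol, so the ring closure has only one regiochemical outcome. Forward, the ether must form with inversion at the carbinol (Mitsunobu), and the arene must attack the terminal epoxide carbon, so that C3 keeps the epoxide configuration. An erythro epoxy alcohol then gives the cis flavan-3-ol directly, with no later correction at C3.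

**17 from 16, and 16 from 15.** The two epoxide oxygens and the two carbinol–vinyl C–C bonds are cut, leading to dialdehyde 15. Both arms are treated identically, so every operation is done twice in one flask. Enantioselective vinyl transfer sets the carbinols, and the tartrate-controlled epoxidation that follows is the matched case: it adds the second centre of each pair and removes any arm of the wrong configuration.

**15 from 14, and 14 from 12.** The O6–benzyl bond is cut, and then four C–H/O–H pairs are added back to give tetraol 12. The position of the tropolone in the sequence is the main design decision. It must exist before the epoxidation, because in the dihydro series the C8=C9 bond is an ordinary trisubstituted allylic alkene that would be epoxidised before a terminal vinyl group. It must not exist during ester reduction, because an alkoxytropone does not tolerate aluminium hydrides. One activated-DMSO oxidation of 12 therefore makes both aldehydes and the tropolone at once.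

**12 from 11, and 11 from 10.** Both esters of 11 are taken back from the two CH2OH groups. The C1–CO2Me bond is then cut to the aryl bromide 10 (palladium-catalysed methoxycarbonylation). Bromine is the right spectator at C1 for the ring closure. A formyl group there would be a second aryl aldehyde ortho to the same side chain, and could close a rival seven-membered ring.

**10 from 9 (key cut).** The C5–C6 bond is cut to two aldehydes. The alternatives are weaker: a C6–C7 aldol cut leaves the two oxygens at unequal oxidation levels, and a C4a–C5 acylation would have to find one position on a crowded arene. The C5–C6 cut instead gives a symmetrical pair of carbonyl carbons, and its product already has both oxygens in place. The precursor 9 is acyclic apart from the arene, and its E-alkene holds the two arms on the same side. Forward, the aldehydes must be reduced in preference to the aryl bromide and the conjugated ester.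

**9 from 8, and 8 from 6.** The aliphatic aldehyde comes from primary alcohol 8. The hydroxy ester 8 is the opened form of the α-arylidene-γ-butyrolactone 6. The lactone serves as an internal protecting group for the C6 alcohol and the C8 carboxyl through the arene chemistry.

**6 from 5, 5 from 4, and 4 from 3.** The O4–benzyl, C1–Br and C4a–CHO bonds are cut in that order. The free phenol at C4 controls both substitutions. Magnesium-mediated formylation can reach only the one free ortho carbon, C4a. Bromination then has only the para carbon, C1, left. The competing idea of lithiating next to an aryl bromide was set aside, because amide bases would be expected to deprotonate between the bromine and the neighbouring benzyloxy group instead.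

**3 from 1 and 2.** The C8=C9 double bond is cut by a Wittig disconnection to commercial 4-(benzyloxy)-3-hydroxybenzaldehyde 1 and the commercial lactone ylide 2. The stabilised ylide gives the E-alkene, which places the aryl group cis to the ring CH2 (the future C7).

## Roads not taken

**Alternative 1:** carbonyl ylide cycloaddition. The cut removes the C6–C7 and C8–C9 bonds together. Forward, Rh2(OAc)4 would convert the ortho-formyl diazoketone A3 into a carbonyl ylide, which adds across the terminal alkyne of the ethynylchroman A2 to give the oxygen-bridged adduct A1. Base-induced opening of the bridge would then give the tropolone oxidation pattern directly.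

- Merits: two ring bonds form in one step, and the plan is convergent, since one flavan arrives intact with A2 and the other is already on A3.
- Weak points: A3 is itself a pentasubstituted arene with a complete flavan at C1 and a diazoketone between a benzyloxy group and a formyl group. The rhodium carbenoid faces seven benzyl ethers and three electron-rich arenes as competitors for the hindered formyl oxygen. The orientation of a monosubstituted alkyne on such an ylide is not secured by any substituent. A2 needs its own asymmetric synthesis and carries a propargylic, ether-bearing C2 that could epimerise.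
- Comparison: this road is better in convergence and in bonds formed per step. The chosen plan sets against it a ring closure with only one possible pairing (two aldehydes), and two flavans grown by the same four operations on one intermediate instead of two separate multistep partners.

**Alternative 2:** double enantioselective conjugate arylation. The cut removes both C2–aryl bonds. Forward, Pd(OCOCF3)2 with a chiral pyridine–oxazoline ligand would add the diboronic acid A5 to two molecules of the chromone A6, giving the bis-flavanone A4 with both C2 centres set.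

- Merits: both C2 centres come from one catalyst in one step, and A6 is trivial to make.
- Weak points: A5 still needs a complete benzotropolone synthesis, so the central ring problem is only moved. One of its C–B bonds sits on the tropone ring at C8, a vinylogous position prone to protodeboronation and outside the arylboronic acid scope of the method. A 5-alkoxychromone is a hindered acceptor. After A4, each unit still needs oxygen at C3 in the cis sense and removal of the C4 carbonyl, on a flavanone whose C2 racemises by ring opening in base.
- Comparison: this road is better for C2 control and for convergence. The chosen plan sets against it that C3 oxygen and the cis relationship come with the epoxide at no extra cost, and that it actually builds the seven-membered ring.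

**Alternative 3:** dichlorocarbene ring expansion. The cut removes C6 from between C5 and C7. Forward, dichlorocarbene from Cl3CCO2Na would add across the C3–C4 enol-ether bond of the naphthoate A8, and the adduct would open with loss of chloride and the O-methyl group to the 6-chlorobenzotropone A7.

- Merits: A8 follows from a classical Stobbe condensation and ring closure, which also fixes the arene substitution pattern, so the bicyclic core is reached in fewer steps than in the chosen plan.
- Weak points: the carbene must attack an aromatic bond that the ester at C2 of A8 makes electron-poor. A7 carries chlorine at C6 where oxygen is needed, and exchanging it calls for forcing hydrolysis. The methylenedioxy bridge needs a strong Lewis acid, which is incompatible with flavan-3-ols, so it would have to be exchanged early.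
- Comparison: this road is shorter to the core. The chosen plan sets against it that both tropolone oxygens arrive at the correct level from the diol, and that every protecting group leaves by hydrogenolysis.

Key step: step 7

Remark: O-benzylation of tropolone 14 is drawn at O6; the O5 regioisomer, if formed, would behave the same way and give the same 21.
Remark: diol 10 is drawn as the cis racemate; a trans isomer would be carried on unchanged, since C5 and C6 lose their configuration in step 10.
Remark: 1, 2 and 18 are taken as purchased; 1 is the 4-O-benzyl ether of 3,4-dihydroxybenzaldehyde and 18 the dibenzyl ether of phloroglucinol.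

## Route

Step 1
Reactants: 1 4-(benzyloxy)-3-hydroxybenzaldehyde; 2 3-(triphenyl-λ5-phosphanylidene)oxolan-2-one
Product: 3 (3E)-3-[4-(benzyloxy)-3-hydroxybenzylidene]oxolan-2-one
Conditions: 2 (1.2 equiv), toluene, 100 °C
Reagents that add atoms: none
Why: Wittig olefination with a stabilised ylide; reversible betaine formation should give the E-alkene (aryl trans to the lactone carbonyl, so cis to the ring CH2), and stabilised ylides tolerate a free phenol.

Step 2
Reactants: 3 (3E)-3-[4-(benzyloxy)-3-hydroxybenzylidene]oxolan-2-one
Product: 4 3-(benzyloxy)-2-hydroxy-6-[(E)-(2-oxooxolan-3-ylidene)methyl]benzaldehyde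
Conditions: MgCl2, Et3N, (CH2O)n, MeCN, 80 °C
Reagents that add atoms: paraformaldehyde (as formaldehyde), C=O
Why: Casnati–Skattebøl ortho-formylation; the magnesium phenoxide delivers formaldehyde only to an ortho carbon, the single free one is the future C4a, and a second formaldehyde oxidises the benzylic alkoxide by hydride transfer.

Step 3
Reactants: 4 3-(benzyloxy)-2-hydroxy-6-[(E)-(2-oxooxolan-3-ylidene)methyl]benzaldehyde
Product: 5 3-(benzyloxy)-5-bromo-2-hydroxy-6-[(E)-(2-oxooxolan-3-ylidene)methyl]benzaldehyde
Conditions: NBS, MeCN, 0 °C to rt
Reagents that add atoms: N-bromosuccinimide, O=C1CCC(=O)N1Br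
Why: Electrophilic aromatic bromination; the only open position activated by the phenol is the para carbon (future C1), as in the bromination of 3-alkoxysalicylaldehydes, and the electron-poor alkylidene lactone should not react with NBS.

Step 4
Reactants: 5 3-(benzyloxy)-5-bromo-2-hydroxy-6-[(E)-(2-oxooxolan-3-ylidene)methyl]benzaldehyde
Product: 6 2,3-bis(benzyloxy)-5-bromo-6-[(E)-(2-oxooxolan-3-ylidene)methyl]benzaldehyde
Conditions: BnBr, K2CO3, DMF, rt
Reagents that add atoms: benzyl bromide, BrCc1ccccc1
Why: Williamson etherification of the salicylaldehyde-type phenoxide; the lactone, aldehyde and aryl bromide are inert to carbonate at room temperature.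

Step 5
Reactants: 6 2,3-bis(benzyloxy)-5-bromo-6-[(E)-(2-oxooxolan-3-ylidene)methyl]benzaldehyde
Product: 8 methyl (2E)-2-[3,4-bis(benzyloxy)-6-bromo-2-formylbenzylidene]-4-hydroxybutanoate, via lithium hydroxy carboxylate 7 (not isolated)
Conditions: LiOH (1.05 equiv), THF/H2O, 0 °C; evaporate; MeI, DMF, 0 °C to rt
Reagents that add atoms: lithium hydroxide, [Li+].[OH-]; iodomethane, CI
Why: Saponification of the γ-lactone followed by SN2 O-methylation of the carboxylate salt; the alcohol is never deprotonated and no acid is used, so the γ-hydroxy ester should not close back, and the alkene geometry is untouched.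

Step 6
Reactants: 8 methyl (2E)-2-[3,4-bis(benzyloxy)-6-bromo-2-formylbenzylidene]-4-hydroxybutanoate
Product: 9 methyl (2E)-2-[3,4-bis(benzyloxy)-6-bromo-2-formylbenzylidene]-4-oxobutanoate
Conditions: Dess–Martin periodinane, NaHCO3, CH2Cl2, 0 °C; used at once
Reagents that add atoms: none
Why: Dess–Martin oxidation of a primary alcohol under buffered, non-basic conditions, chosen so that the enolisable CH2CHO arm neither isomerises nor condenses with the aryl aldehyde.

Step 7
Reactants: 9 methyl (2E)-2-[3,4-bis(benzyloxy)-6-bromo-2-formylbenzylidene]-4-oxobutanoate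
Product: 10 methyl (5R*,6S*)-3,4-bis(benzyloxy)-1-bromo-5,6-dihydroxy-6,7-dihydro-5H-benzo[7]annulene-8-carboxylate
Conditions: SmI2 (2.4 equiv), THF, 0.005 M, −78 to 0 °C; aq. NH4Cl
Reagents that add atoms: none
Why: SmI2 transfers one electron to the aryl aldehyde (the more easily reduced, benzylic ketyl), the samarium-bound ketyl carbon C5 adds to the samarium-coordinated aliphatic aldehyde carbon C6, and a second electron transfer gives the samarium diolate that is protonated on work-up. The closest known reaction type is the SmI2-mediated intramolecular pinacol coupling of dialdehydes and keto aldehydes to cyclic 1,2-diols, which is established for five- to seven-membered carbocycles. The seven-membered ring closes by 7-exo-trig attack of the C5 ketyl on the C6 carbonyl, eased because C4a, C9a, C9 and C8 are held coplanar by the arene and the E-alkene so that only C7 has to rotate into place. C5 and C6 should form as the cis-diol because both oxygens stay bound to trivalent samarium in the coupling transition state; both centres are erased in step 10, so a trans isomer would converge. The step needs the aldehydes to be reduced in preference to the aryl bromide, the benzyl ethers and the aryl-conjugated ester, which SmI2 in THF without HMPA or other strong donor ligands secures. Ketyl–alkene addition cannot compete because either ketyl would have to close a four-membered ring or attack 5-endo to reach C8=C9, and with only two aldehydes present no other pinacol pairing exists. High dilution suppresses intermolecular coupling, and the low temperature and neutral medium keep the CH2CHO arm from aldol closure onto the aryl aldehyde before the ketyl forms.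

Step 8
Reactants: 10 methyl (5R*,6S*)-3,4-bis(benzyloxy)-1-bromo-5,6-dihydroxy-6,7-dihydro-5H-benzo[7]annulene-8-carboxylate
Product: 11 dimethyl (5R*,6S*)-3,4-bis(benzyloxy)-5,6-dihydroxy-6,7-dihydro-5H-benzo[7]annulene-1,8-dicarboxylate
Conditions: Pd(OAc)2 (5 mol %), Xantphos (6 mol %), CO (1 atm), Et3N, MeOH/toluene, 70 °C
Reagents that add atoms: carbon monoxide, [C-]#[O+]; methanol, CO
Why: Palladium-catalysed methoxycarbonylation of an aryl bromide (oxidative addition to zerovalent palladium, CO insertion, methanolysis of the acyl complex); the free diol and the conjugated ester are spectators under these weakly basic conditions.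

Step 9
Reactants: 11 dimethyl (5R*,6S*)-3,4-bis(benzyloxy)-5,6-dihydroxy-6,7-dihydro-5H-benzo[7]annulene-1,8-dicarboxylate
Product: 12 (5R*,6S*)-3,4-bis(benzyloxy)-1,8-bis(hydroxymethyl)-6,7-dihydro-5H-benzo[7]annulene-5,6-diol
Conditions: i-Bu2AlH (8 equiv), CH2Cl2/THF, −78 to 0 °C; aq. KNaC4H4O6
Reagents that add atoms: none
Why: Aluminium hydride reduction of both esters to primary alcohols (1,2-reduction of the conjugated ester); it is done here because no tropone is yet present to compete for hydride.

Step 10
Reactants: 12 (5R*,6S*)-3,4-bis(benzyloxy)-1,8-bis(hydroxymethyl)-6,7-dihydro-5H-benzo[7]annulene-5,6-diol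
Product: 14 3,4-bis(benzyloxy)-6-hydroxy-5-oxo-5H-benzo[7]annulene-1,8-dicarbaldehyde, via 5,6-dione 13 (not isolated)
Conditions: (COCl)2, DMSO, CH2Cl2, −78 °C; Et3N, −78 to 0 °C
Reagents that add atoms: none
Why: Swern oxidation of all four hydroxyls; activated DMSO oxidises vicinal diols to 1,2-diones without C–C cleavage, and dione 13 enolises through its doubly activated C7–H to the conjugated tropolone 14, which removes both pinacol stereocentres.

Step 11
Reactants: 14 3,4-bis(benzyloxy)-6-hydroxy-5-oxo-5H-benzo[7]annulene-1,8-dicarbaldehyde
Product: 15 3,4,6-tris(benzyloxy)-5-oxo-5H-benzo[7]annulene-1,8-dicarbaldehyde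
Conditions: BnBr, K2CO3, DMF, 0 °C to rt
Reagents that add atoms: benzyl bromide, BrCc1ccccc1
Why: O-alkylation of the tropolonate; it removes the acidic, titanium-binding hydroxyl before the zinc, titanium and Mitsunobu steps.

Step 12
Reactants: 15 3,4,6-tris(benzyloxy)-5-oxo-5H-benzo[7]annulene-1,8-dicarbaldehyde
Product: 16 3,4,6-tris(benzyloxy)-1,8-bis[(1R)-1-hydroxyprop-2-en-1-yl]-5H-benzo[7]annulen-5-one
Conditions: Zn(CH=CH2)2 (4 equiv), (+)-DAIB [(2R)-3-exo-(dimethylamino)isoborneol, 20 mol %], toluene, −20 to 0 °C
Reagents that add atoms: divinylzinc, C=C[Zn]C=C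
Why: Amino-alcohol-catalysed enantioselective addition of an alkenylzinc to aldehydes; the chiral zinc aminoalkoxide should deliver vinyl to the Re face of each formyl group (the sense opposite to that of (−)-DAIB) to set both (1R) carbinols, and organozinc reagents add 1,2 to aldehydes while leaving the tropone carbonyl alone.

Step 13
Reactants: 16 3,4,6-tris(benzyloxy)-1,8-bis[(1R)-1-hydroxyprop-2-en-1-yl]-5H-benzo[7]annulen-5-one
Product: 17 3,4,6-tris(benzyloxy)-1,8-bis{(S)-hydroxy[(2R)-oxiran-2-yl]methyl}-5H-benzo[7]annulen-5-one
Conditions: Ti(OiPr)4 (0.6 equiv), L-(+)-diisopropyl tartrate (0.75 equiv), t-BuOOH (4 equiv), 4 Å molecular sieves, CH2Cl2, −20 °C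
Reagents that add atoms: tert-butyl hydroperoxide, CC(C)(C)OO
Why: Sharpless asymmetric epoxidation of secondary allylic alcohols in the matched sense; with L-(+)-tartrate the (1R) carbinols are the fast-reacting ones and give the erythro epoxy alcohols with (2R) oxiranes, any (1S) arm stays behind as a separable mono-epoxide, and the polarised, electron-poor tropone double bonds should not be attacked by the electrophilic titanium peroxide.

Step 14
Reactants: 17 3,4,6-tris(benzyloxy)-1,8-bis{(S)-hydroxy[(2R)-oxiran-2-yl]methyl}-5H-benzo[7]annulen-5-one; 18 3,5-bis(benzyloxy)phenol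
Product: 19 3,4,6-tris(benzyloxy)-1,8-bis{(R)-[3,5-bis(benzyloxy)phenoxy][(2R)-oxiran-2-yl]methyl}-5H-benzo[7]annulen-5-one
Conditions: 18 (2.6 equiv), PPh3, DIAD, toluene, 0 °C to rt
Reagents that add atoms: none
Why: Mitsunobu etherification; the phenoxide displaces the oxyphosphonium group by SN2 with inversion at each carbinol, giving the threo aryl ethers needed for the cis series, and ionisation is disfavoured by the adjacent epoxide oxygen and the electron-poor benzotropone.

Step 15
Reactants: 19 3,4,6-tris(benzyloxy)-1,8-bis{(R)-[3,5-bis(benzyloxy)phenoxy][(2R)-oxiran-2-yl]methyl}-5H-benzo[7]annulen-5-one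
Product: 20 3,4,6-tris(benzyloxy)-1,8-bis[(2R,3R)-5,7-bis(benzyloxy)-3-hydroxy-3,4-dihydro-2H-chromen-2-yl]-5H-benzo[7]annulen-5-one
Conditions: AuCl3 (10 mol %), AgOTf (30 mol %), ClCH2CH2Cl, 0 °C to rt
Reagents that add atoms: none
Why: Gold-catalysed intramolecular Friedel–Crafts alkylation of an electron-rich aryl ether by its epoxide (6-endo attack at the terminal carbon, as in the cyclisation of aryl glycidyl ethers to chroman-3-ols); the two carbons ortho to the ether oxygen are equivalent, and C3 keeps the epoxide configuration while C2 is untouched, so each chroman should be 2,3-cis (2R,3R).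

Step 16
Reactants: 20 3,4,6-tris(benzyloxy)-1,8-bis[(2R,3R)-5,7-bis(benzyloxy)-3-hydroxy-3,4-dihydro-2H-chromen-2-yl]-5H-benzo[7]annulen-5-one
Product: 21 theaflavin
Conditions: H2 (1 atm), Pd(OH)2/C, THF/MeOH, rt; filtered under argon
Reagents that add atoms: none
Why: Hydrogenolysis of seven benzyl ethers under neutral conditions; the tropolone ether should cleave fastest, and stopping at the uptake for seven benzyl groups spares the tropolone ring and the flavan C2–O1 bonds.

## Compound list

1 | 4-(benzyloxy)-3-hydroxybenzaldehyde | O=Cc1ccc(OCc2ccccc2)c(O)c1 | starting material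
2 | 3-(triphenyl-λ5-phosphanylidene)oxolan-2-one | O=C1OCCC1=P(c1ccccc1)(c1ccccc1)c1ccccc1 | starting material
3 | (3E)-3-[4-(benzyloxy)-3-hydroxybenzylidene]oxolan-2-one | O=C1OCC/C1=C\c1ccc(OCc2ccccc2)c(O)c1 | intermediate
4 | 3-(benzyloxy)-2-hydroxy-6-[(E)-(2-oxooxolan-3-ylidene)methyl]benzaldehyde | O=C1OCC/C1=C\c1ccc(OCc2ccccc2)c(O)c1C=O | intermediate
5 | 3-(benzyloxy)-5-bromo-2-hydroxy-6-[(E)-(2-oxooxolan-3-ylidene)methyl]benzaldehyde | O=C1OCC/C1=C\c1c(Br)cc(OCc2ccccc2)c(O)c1C=O | intermediate
6 | 2,3-bis(benzyloxy)-5-bromo-6-[(E)-(2-oxooxolan-3-ylidene)methyl]benzaldehyde | O=C1OCC/C1=C\c1c(Br)cc(OCc2ccccc2)c(OCc2ccccc2)c1C=O | intermediate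
7 | lithium (2E)-2-[3,4-bis(benzyloxy)-6-bromo-2-formylbenzylidene]-4-hydroxybutanoate | OCC/C(=C\c1c(Br)cc(OCc2ccccc2)c(OCc2ccccc2)c1C=O)C(=O)[O-].[Li+] | intermediate
8 | methyl (2E)-2-[3,4-bis(benzyloxy)-6-bromo-2-formylbenzylidene]-4-hydroxybutanoate | OCC/C(=C\c1c(Br)cc(OCc2ccccc2)c(OCc2ccccc2)c1C=O)C(=O)OC | intermediate
9 | methyl (2E)-2-[3,4-bis(benzyloxy)-6-bromo-2-formylbenzylidene]-4-oxobutanoate | O=CC/C(=C\c1c(Br)cc(OCc2ccccc2)c(OCc2ccccc2)c1C=O)C(=O)OC | intermediate
10 | methyl (5R*,6S*)-3,4-bis(benzyloxy)-1-bromo-5,6-dihydroxy-6,7-dihydro-5H-benzo[7]annulene-8-carboxylate (cis, racemic, one enantiomer drawn) | COC(=O)C1=Cc2c(Br)cc(OCc3ccccc3)c(OCc3ccccc3)c2[C@@H](O)[C@@H](O)C1 | intermediate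
11 | dimethyl (5R*,6S*)-3,4-bis(benzyloxy)-5,6-dihydroxy-6,7-dihydro-5H-benzo[7]annulene-1,8-dicarboxylate (cis, racemic) | COC(=O)C1=Cc2c(C(=O)OC)cc(OCc3ccccc3)c(OCc3ccccc3)c2[C@@H](O)[C@@H](O)C1 | intermediate
12 | (5R*,6S*)-3,4-bis(benzyloxy)-1,8-bis(hydroxymethyl)-6,7-dihydro-5H-benzo[7]annulene-5,6-diol (cis, racemic) | OCC1=Cc2c(CO)cc(OCc3ccccc3)c(OCc3ccccc3)c2[C@@H](O)[C@@H](O)C1 | intermediate
13 | 3,4-bis(benzyloxy)-5,6-dioxo-6,7-dihydro-5H-benzo[7]annulene-1,8-dicarbaldehyde | O=CC1=Cc2c(C=O)cc(OCc3ccccc3)c(OCc3ccccc3)c2C(=O)C(=O)C1 | intermediate
14 | 3,4-bis(benzyloxy)-6-hydroxy-5-oxo-5H-benzo[7]annulene-1,8-dicarbaldehyde | O=CC1=Cc2c(C=O)cc(OCc3ccccc3)c(OCc3ccccc3)c2C(=O)C(O)=C1 | intermediate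
15 | 3,4,6-tris(benzyloxy)-5-oxo-5H-benzo[7]annulene-1,8-dicarbaldehyde | O=CC1=Cc2c(C=O)cc(OCc3ccccc3)c(OCc3ccccc3)c2C(=O)C(OCc2ccccc2)=C1 | intermediate
16 | 3,4,6-tris(benzyloxy)-1,8-bis[(1R)-1-hydroxyprop-2-en-1-yl]-5H-benzo[7]annulen-5-one | C=C[C@@H](O)C1=Cc2c([C@H](O)C=C)cc(OCc3ccccc3)c(OCc3ccccc3)c2C(=O)C(OCc2ccccc2)=C1 | intermediate
17 | 3,4,6-tris(benzyloxy)-1,8-bis{(S)-hydroxy[(2R)-oxiran-2-yl]methyl}-5H-benzo[7]annulen-5-one | O[C@H]([C@H]4CO4)C1=Cc2c([C@H](O)[C@H]4CO4)cc(OCc3ccccc3)c(OCc3ccccc3)c2C(=O)C(OCc2ccccc2)=C1 | intermediate
18 | 3,5-bis(benzyloxy)phenol | Oc1cc(OCc2ccccc2)cc(OCc2ccccc2)c1 | starting material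
19 | 3,4,6-tris(benzyloxy)-1,8-bis{(R)-[3,5-bis(benzyloxy)phenoxy][(2R)-oxiran-2-yl]methyl}-5H-benzo[7]annulen-5-one | O(c5cc(OCc6ccccc6)cc(OCc6ccccc6)c5)[C@@H]([C@H]4CO4)C1=Cc2c([C@@H](Oc5cc(OCc6ccccc6)cc(OCc6ccccc6)c5)[C@H]4CO4)cc(OCc3ccccc3)c(OCc3ccccc3)c2C(=O)C(OCc2ccccc2)=C1 | intermediate
20 | 3,4,6-tris(benzyloxy)-1,8-bis[(2R,3R)-5,7-bis(benzyloxy)-3-hydroxy-3,4-dihydro-2H-chromen-2-yl]-5H-benzo[7]annulen-5-one | O=C1C(OCc2ccccc2)=CC([C@H]4Oc5cc(OCc6ccccc6)cc(OCc6ccccc6)c5C[C@H]4O)=Cc2c([C@H]4Oc5cc(OCc6ccccc6)cc(OCc6ccccc6)c5C[C@H]4O)cc(OCc3ccccc3)c(OCc3ccccc3)c21 | intermediate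
21 | theaflavin, 3,4,6-trihydroxy-1,8-bis[(2R,3R)-3,5,7-trihydroxy-3,4-dihydro-2H-chromen-2-yl]-5H-benzo[7]annulen-5-one | O=c1cc([C@H]2Oc3cc(O)cc(O)c3C[C@H]2O)cc2c([C@H]3Oc4cc(O)cc(O)c4C[C@H]3O)cc(O)c(O)c2c1O | target

## Step count and least certain steps

Total: 16 steps. Longest linear sequence: 16 steps (1 to 21; 2 and 18 are purchased).

**Step 7 (key step).** The most likely failure is that ring closure loses to a faster process. The enolisable CH2CHO arm can condense with the neighbouring aryl aldehyde (aldol closure and dehydration toward a naphthalene), or a ketyl can couple intermolecularly, because closing a seven-membered ring is slower than the five- and six-membered cases. Fallback, from 9 back to 10: the two aldehydes are coupled reductively to the alkene with low-valent titanium (TiCl3, Zn(Cu), DME, slow addition at reflux), giving methyl 3,4-bis(benzyloxy)-1-bromo-7H-benzo[7]annulene-8-carboxylate F1. Catalytic OsO4 with N-methylmorpholine N-oxide then dihydroxylates the electron-richer, styrene-type C5=C6 bond in preference to the ester-conjugated C8=C9 bond. This gives cis-diol 10 through the same C5–C6 bond.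

**Step 12.** Enantioface selection may be poor, or vinyl transfer incomplete. Salt-free divinylzinc is hard to prepare, and the α-alkoxytropone can bind zinc and compete with the chiral aminoalkoxide. The two formyl groups also differ, one being aryl-bound and one on the tropone ring. Fallback, from 15 back to 17: an unselective, aldehyde-specific Nozaki–Hiyama–Kishi vinylation (CH2=CHBr, CrCl2, NiCl2 cat., DMF) gives 3,4,6-tris(benzyloxy)-1,8-bis(1-hydroxyprop-2-en-1-yl)-5H-benzo[7]annulen-5-one as all four stereoisomers F2. Step 13 is then run with stoichiometric Ti(OiPr)4 and L-(+)-diisopropyl tartrate as a double kinetic resolution. Only the (1R,1′R) isomer is epoxidised on both arms and gives 17. The cost is that at most one quarter of the material can be used.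

**Step 14.** Inversion may be incomplete through partial ionisation of the activated carbinol on the C1 arm (benzylic, para to an oxygen), or the hindered, electron-rich phenol may react sluggishly or be C-alkylated. Either would erode the 2,3-cis relationship or the conversion on one arm. Fallback, from 17 and 18 back to 20, with the order of the two ring bonds reversed: phenol 18 is first alkylated at an ortho carbon by the terminal epoxide carbon of each arm (Sc(OTf)3 cat. in CH2Cl2, or (CF3)2CHOH as solvent). This gives 3,4,6-tris(benzyloxy)-1,8-bis{(1S,2R)-3-[2,4-bis(benzyloxy)-6-hydroxyphenyl]-1,2-dihydroxypropyl}-5H-benzo[7]annulen-5-one F3. An intramolecular Mitsunobu etherification (PPh3, DIAD) then closes each pyran ring by attack of the phenol on the benzylic carbinol with inversion, which is more reliably SN2 for a six-membered closure, and gives 20 directly.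

**Step 16.** Over-reduction is the concern: saturation of the tropolone ring, or hydrogenolysis of the benzylic C2–O1 bonds, before the last of seven benzyl ethers has left. Fallback, from 20 to 21, non-reductive: BCl3 with pentamethylbenzene as cation scavenger in CH2Cl2 at −78 °C cleaves aryl benzyl ethers by Lewis-acid-assisted benzyl transfer. No new compound is formed (F0).

**Step 5.** The γ-hydroxy ester 8 may close back to lactone 6 during isolation or on the way to the oxidation, since the ester and the hydroxyethyl arm sit on the same trigonal carbon. Fallback, from 6 back to 9: after hydrolysis and methylation as before, the alcohol is silylated in the same flask (Et3SiCl, imidazole) to give methyl (2E)-2-[3,4-bis(benzyloxy)-6-bromo-2-formylbenzylidene]-4-[(triethylsilyl)oxy]butanoate F4. The primary triethylsilyl ether is then oxidised directly to the aldehyde under Swern conditions ((COCl)2, DMSO, then Et3N), so that free 8 is never handled, and the route rejoins at 9.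

## Further compounds

F1 | step 7 | methyl 3,4-bis(benzyloxy)-1-bromo-7H-benzo[7]annulene-8-carboxylate | COC(=O)C1=Cc2c(Br)cc(OCc3ccccc3)c(OCc3ccccc3)c2C=CC1
F2 | step 12 | 3,4,6-tris(benzyloxy)-1,8-bis(1-hydroxyprop-2-en-1-yl)-5H-benzo[7]annulen-5-one (mixture of all four stereoisomers) | OC(C=C)C1=Cc2c(C(O)C=C)cc(OCc3ccccc3)c(OCc3ccccc3)c2C(=O)C(OCc2ccccc2)=C1
F3 | step 14 | 3,4,6-tris(benzyloxy)-1,8-bis{(1S,2R)-3-[2,4-bis(benzyloxy)-6-hydroxyphenyl]-1,2-dihydroxypropyl}-5H-benzo[7]annulen-5-one | O[C@H]([C@H](O)Cc4c(O)cc(OCc5ccccc5)cc4OCc4ccccc4)C1=Cc2c([C@H](O)[C@H](O)Cc4c(O)cc(OCc5ccccc5)cc4OCc4ccccc4)cc(OCc3ccccc3)c(OCc3ccccc3)c2C(=O)C(OCc2ccccc2)=C1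
F0 | step 16 | none | none
F4 | step 5 | methyl (2E)-2-[3,4-bis(benzyloxy)-6-bromo-2-formylbenzylidene]-4-[(triethylsilyl)oxy]butanoate | CC[Si](CC)(CC)OCC/C(=C\c1c(Br)cc(OCc2ccccc2)c(OCc2ccccc2)c1C=O)C(=O)OC
A1 | alternative 1 | 6,9-epoxy-6,9-dihydro-5H-benzo[7]annulen-5-one carrying both protected flavans (mixture of bridgehead diastereomers) | O=C1C2OC(C([C@H]3Oc4cc(OCc5ccccc5)cc(OCc5ccccc5)c4C[C@H]3OCc3ccccc3)=C2)c2c([C@H]3Oc4cc(OCc5ccccc5)cc(OCc5ccccc5)c4C[C@H]3OCc3ccccc3)cc(OCc3ccccc3)c(OCc3ccccc3)c21
A2 | alternative 1 | (2R,3R)-3,5,7-tris(benzyloxy)-2-ethynylchromane | C#C[C@H]1Oc2cc(OCc3ccccc3)cc(OCc3ccccc3)c2C[C@H]1OCc1ccccc1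
A3 | alternative 1 | 2-diazo-1-{2,3-bis(benzyloxy)-6-formyl-5-[(2R,3R)-3,5,7-tris(benzyloxy)chroman-2-yl]phenyl}ethan-1-one | [N-]=[N+]=CC(=O)c1c(OCc2ccccc2)c(OCc2ccccc2)cc([C@H]2Oc3cc(OCc4ccccc4)cc(OCc4ccccc4)c3C[C@H]2OCc2ccccc2)c1C=O
A4 | alternative 2 | 1,8-bis[(2S)-5,7-bis(benzyloxy)-4-oxochroman-2-yl]-3,4,6-tris(benzyloxy)-5H-benzo[7]annulen-5-one | O=c1c(OCc2ccccc2)cc([C@H]3Oc4cc(OCc5ccccc5)cc(OCc5ccccc5)c4C(=O)C3)cc2c([C@H]3Oc4cc(OCc5ccccc5)cc(OCc5ccccc5)c4C(=O)C3)cc(OCc3ccccc3)c(OCc3ccccc3)c12
A5 | alternative 2 | [3,4,6-tris(benzyloxy)-5-oxo-5H-benzo[7]annulene-1,8-diyl]diboronic acid | OB(O)C1=Cc2c(B(O)O)cc(OCc3ccccc3)c(OCc3ccccc3)c2C(=O)C(OCc2ccccc2)=C1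
A6 | alternative 2 | 5,7-bis(benzyloxy)-4H-chromen-4-one | O=c1ccoc2cc(OCc3ccccc3)cc(OCc3ccccc3)c12
A7 | alternative 3 | methyl 1-bromo-6-chloro-3,4-methylenedioxy-5-oxo-5H-benzo[7]annulene-8-carboxylate | O=c1c(Cl)cc(C(=O)OC)cc2c(Br)cc3OCOc3c12
A8 | alternative 3 | methyl 8-bromo-4-methoxy-5,6-methylenedioxy-2-naphthoate | COC(=O)c1cc(OC)c2c3OCOc3cc(Br)c2c1
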